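**Plan**
1. Ring numbering for the discussion: C1 (carbinol), C2, C3, C4 (CMeBr), C5 (CHCl), C6. Retrosynthetic cuts, in order: the two O–Si bonds; the exocyclic C=CH2 (ketone methylenation); the side-chain CH2–CH(OH) bond (aldol with 3-methylbut-2-enal); C4–Br (reopening of an oxygen bridge); C4–O and C5–Cl together (chloroetherification); the ring C4=C5 bond (RCM); C1–C6 (allylation) and C1–C2 (Grignard acylation of oxalate).
2. Forward: oxalate → α-keto ester → tertiary carbinol → cyclohexene by RCM → oxanorbornane by chloroetherification → methyl ketone → bridge reopened to the bromochloride → aldol, methylenation, desilylation.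
3. Enabling feature: on the cyclohexane the C1 oxygen is cis to the C4 bromine and trans to the C5 chlorine, so this oxygen can be tied across the ring to C4 (a 7-oxabicyclo[2.2.1]heptane, ring in a boat) while chlorine adds to C5 on the opposite face.
4. Stereochemistry: C1 from a catalyst-controlled allylboration; C5 and C4 relayed from C1 through the oxygen bridge (anti addition, then replacement of the bridge oxygen by bromide with retention through the chloronium); the side-chain carbinol from a catalyst-controlled aldol addition.

Key step: step 4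

Assumption: the absolute sense of induction of the chiral catalysts in steps 2 and 8 is not taken for granted on these substrates; in each case the catalyst antipode is used that attacks the carbonyl face named in the step.

Step 1
Reactants: 1 dimethyl oxalate; 2 4-bromo-2-methylbut-1-ene
Product: 4 methyl 5-methyl-2-oxohex-5-enoate, via Grignard reagent 3 (not isolated)
Conditions: 2, Mg, THF, rt; then added to 1 (2 equiv), THF/Et2O, −78 °C; aq. NH4Cl
Reagents that add atoms: none
Why: Grignard mono-acylation with a dialkyl oxalate; with inverse addition at −78 °C the tetrahedral magnesium alkoxide should persist until work-up, so the α-keto ester is not exposed to a second equivalent of the reagent.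

Step 2
Reactants: 4 methyl 5-methyl-2-oxohex-5-enoate; 5 allylboronic acid pinacol ester
Product: 6 methyl (2R)-2-hydroxy-2-(3-methylbut-3-en-1-yl)pent-4-enoate
Conditions: 5 (1.5 equiv), chiral valine-derived aminophenol catalyst (3 mol%), NaOt-Bu (cat.), MeOH (1.5 equiv), toluene, 22 °C
Reagents that add atoms: none
Why: catalytic enantioselective allylboration of an α-keto ester by an aminophenol-bound allylboron species; the catalyst should differentiate the ester from the alkyl chain and deliver allyl to the Re face of the ketone carbon (the later ring C1), which sets (R).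

Step 3
Reactants: 6 methyl (2R)-2-hydroxy-2-(3-methylbut-3-en-1-yl)pent-4-enoate
Product: 7 methyl (1R)-1-hydroxy-4-methylcyclohex-3-ene-1-carboxylate
Conditions: Grubbs II (3 mol%), CH2Cl2, 40 °C
Reagents that add atoms: none
Why: ring-closing metathesis between the monosubstituted and the 1,1-disubstituted alkene should close the trisubstituted cyclohexene with loss of ethene; the free tertiary alcohol and the ester are tolerated and the stereocentre is not touched.

Step 4
Reactants: 7 methyl (1R)-1-hydroxy-4-methylcyclohex-3-ene-1-carboxylate
Product: 8 methyl (1R,3S,4S)-3-chloro-4-methyl-7-oxabicyclo[2.2.1]heptane-1-carboxylate (chlorine endo)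
Conditions: NCS (1.1 equiv), Ph3P=S (10 mol%), CH2Cl2, −20 °C → rt
Reagents that add atoms: N-chlorosuccinimide, O=C1CCC(=O)N1Cl
Why: Sulfide-activated NCS transfers Cl+ to the C4=C5 alkene, and on the face opposite the C1 hydroxyl the developing chloronium is opened at the tertiary carbon C4 by that hydroxyl, the cyclohexene passing through a boat so that C4–O and C5–Cl form in one anti addition. The closest known reaction type is the transannular haloetherification by which 4-alkylcyclohex-3-en-1-ols of the terpinen-4-ol kind give 2-endo-halo-1,4-epoxycyclohexanes. The one new ring, the oxolane O–C1–C2–C3–C4, closes in a 5-exo mode with respect to the alkene (C5 stays outside it; traced through C6 and C5 the same O–C4 bond is a 5-endo closure), and this makes the 7-oxabicyclo[2.2.1]heptane. C4 is fixed by the tether, because the oxygen can only bond on the ring face it already occupies, and C5 by the anti course of the addition, which leaves chlorine endo, that is trans to the C1 oxygen as the target requires. The step needs O–C4 rather than O–C5 bonding and capture by the hydroxyl rather than by the ester carbonyl on the other face: Markovnikov polarisation and ring size (attack at C5 would give an oxetane) secure the first, and the much higher nucleophilicity of the hydroxyl, together with the fact that the ester could only turn over by losing its methyl group, secures the second.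

Step 5
Reactants: 8 methyl (1R,3S,4S)-3-chloro-4-methyl-7-oxabicyclo[2.2.1]heptane-1-carboxylate
Product: 10 1-[(1R,3S,4S)-3-chloro-4-methyl-7-oxabicyclo[2.2.1]heptan-1-yl]ethan-1-one, via Weinreb amide 9 (not isolated)
Conditions: Me(MeO)NH·HCl (1.5 equiv), i-PrMgCl (3.0 equiv), THF, −20 °C; then MeMgBr (3 equiv), −20 → 0 °C; aq. NH4Cl
Reagents that add atoms: methylmagnesium bromide, C[Mg]Br; N,O-dimethylhydroxylamine hydrochloride, CNOC.Cl (its atoms are in 9 only)
Why: magnesium-amide aminolysis of the ester to the N-methoxy-N-methylamide, followed in the same flask by Grignard addition whose chelated adduct releases the methyl ketone only on work-up; the ether bridge and the neopentyl-type endo chloride (no anti-periplanar β-hydrogen) should be inert, and all carbanion chemistry is finished before the tertiary bromide exists.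

Step 6
Reactants: 10 1-[(1R,3S,4S)-3-chloro-4-methyl-7-oxabicyclo[2.2.1]heptan-1-yl]ethan-1-one
Product: 11 1-[(1R,3S,4S)-4-bromo-3-chloro-1-hydroxy-4-methylcyclohexyl]ethan-1-one
Conditions: BBr3 (2.5 equiv), CH2Cl2, −78 → −30 °C; pH 7 buffer
Reagents that add atoms: boron tribromide, BrB(Br)Br
Why: Proposed new method: boron held between the acetyl oxygen and the bridge oxygen turns the ether into a leaving group, only the C4–O bond can ionise because C1 is α to the carbonyl, the endo chlorine on C5 lies almost anti-periplanar to that bond and bridges the developing cation as a chloronium on its own face, and bromide then opens the chloronium at the tertiary carbon C4 from the face the oxygen has just left, which should give C4–Br with retention (cis to the C1 oxygen, trans to Cl) while the C1 oxygen stays bound to boron and cannot close again; the closest known reaction types are the cleavage of bridged and tertiary ethers to tertiary bromides by boron bromides and the retentive substitution of trans-β-halo alcohols through halonium ions.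

Step 7
Reactants: 11 1-[(1R,3S,4S)-4-bromo-3-chloro-1-hydroxy-4-methylcyclohexyl]ethan-1-one
Product: 12 trimethyl{[(1R,3S,4S)-4-bromo-3-chloro-4-methyl-1-{1-[(trimethylsilyl)oxy]ethenyl}cyclohexyl]oxy}silane
Conditions: TMSOTf (2.5 equiv), Et3N (3 equiv), CH2Cl2, 0 °C
Reagents that add atoms: trimethylsilyl trifluoromethanesulfonate, C[Si](C)(C)OS(=O)(=O)C(F)(F)F
Why: soft enolisation and silylation in one operation: the tertiary alcohol is capped and the methyl ketone, enolisable on one side only, becomes its trimethylsilyl enol ether, the amine being too weak a base at 0 °C to eliminate the tertiary bromide.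

Step 8
Reactants: 12 the bis-silyl compound of step 7; 13 3-methylbut-2-enal
Product: 14 (3S)-1-[(1R,3S,4S)-4-bromo-3-chloro-4-methyl-1-(trimethylsilyloxy)cyclohexyl]-3-hydroxy-5-methylhex-4-en-1-one
Conditions: 13 (1.2 equiv), SiCl4 (1.5 equiv), chiral binaphthyldiamine-derived bisphosphoramide (5 mol%), i-Pr2NEt (10 mol%), CH2Cl2, −78 °C; aq. KF/NaHCO3
Reagents that add atoms: none
Why: catalytic enantioselective Mukaiyama aldol addition (Lewis-base-activated SiCl4) of a methyl-ketone silyl enol ether to a conjugated aldehyde, which reacts 1,2; the chiral trichlorosilyl cation should expose the Si face of the aldehyde and so set (3S) under catalyst control, since C1 carries two nearly identical CH2 arms and exerts little bias of its own.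

Step 9
Reactants: 14 the (3S)-aldol of step 8
Product: 15 (3S)-1-[(1R,3S,4S)-4-bromo-3-chloro-4-methyl-1-(trimethylsilyloxy)cyclohexyl]-5-methyl-3-(triethylsilyloxy)hex-4-en-1-one
Conditions: TESOTf, 2,6-lutidine, CH2Cl2, −78 °C
Reagents that add atoms: triethylsilyl trifluoromethanesulfonate, CC[Si](CC)(CC)OS(=O)(=O)C(F)(F)F
Why: standard silylation of a secondary alcohol, which blocks retro-aldol and β-elimination and keeps the hydroxyl from consuming the titanium reagent of the next step.

Step 10
Reactants: 15 the β-triethylsilyloxy ketone of step 9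
Product: 16 {[(1R,3S,4S)-4-bromo-3-chloro-4-methyl-1-[(4S)-6-methyl-4-(triethylsilyloxy)hepta-1,5-dien-2-yl]cyclohexyl]oxy}trimethylsilane
Conditions: Tebbe reagent (2 equiv), pyridine (cat.), THF/toluene, −40 → 0 °C; aq. NaHCO3
Reagents that add atoms: Tebbe reagent, C[Al-]1(C)C[Ti]([Cl+]1)(C1C=CC=C1)C1C=CC=C1
Why: Tebbe methylenation; the small, weakly basic titanium methylidene should convert the hindered, enolisable β-silyloxy ketone into the 1,1-disubstituted alkene through an oxatitanacyclobutane without elimination, and it does not attack alkyl halides or silyl ethers.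

Step 11
Reactants: 16 the bis-silyl ether of step 10
Product: 17 (1R,3S,4S)-4-bromo-3-chloro-1-[(4S)-4-hydroxy-6-methylhepta-1,5-dien-2-yl]-4-methylcyclohexan-1-ol
Conditions: HF·pyridine, pyridine, THF, 0 °C → rt
Reagents that add atoms: none
Why: fluoride-driven cleavage of both silyl ethers under buffered, non-basic conditions that should neither ionise the allylic alcohols nor eliminate the tertiary bromide, so the four stereocentres are delivered unchanged.

**Compound list**
1 | dimethyl oxalate | COC(=O)C(=O)OC | starting material
2 | 4-bromo-2-methylbut-1-ene | C=C(C)CCBr | starting material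
3 | (3-methylbut-3-en-1-yl)magnesium bromide | C=C(C)CC[Mg]Br | intermediate (not isolated)
4 | methyl 5-methyl-2-oxohex-5-enoate | COC(=O)C(=O)CCC(C)=C | intermediate
5 | allylboronic acid pinacol ester | C=CCB1OC(C)(C)C(C)(C)O1 | starting material
6 | methyl (2R)-2-hydroxy-2-(3-methylbut-3-en-1-yl)pent-4-enoate | COC(=O)[C@](O)(CC=C)CCC(C)=C | intermediate
7 | methyl (1R)-1-hydroxy-4-methylcyclohex-3-ene-1-carboxylate | COC(=O)[C@@]1(O)CCC(C)=CC1 | intermediate
8 | methyl (1R,3S,4S)-3-chloro-4-methyl-7-oxabicyclo[2.2.1]heptane-1-carboxylate (3-endo-Cl) | COC(=O)[C@@]1(O2)CC[C@@]2(C)[C@@H](Cl)C1 | intermediate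
9 | (1R,3S,4S)-3-chloro-N-methoxy-N,4-dimethyl-7-oxabicyclo[2.2.1]heptane-1-carboxamide | CON(C)C(=O)[C@@]1(O2)CC[C@@]2(C)[C@@H](Cl)C1 | intermediate (not isolated)
10 | 1-[(1R,3S,4S)-3-chloro-4-methyl-7-oxabicyclo[2.2.1]heptan-1-yl]ethan-1-one | CC(=O)[C@@]1(O2)CC[C@@]2(C)[C@@H](Cl)C1 | intermediate
11 | 1-[(1R,3S,4S)-4-bromo-3-chloro-1-hydroxy-4-methylcyclohexyl]ethan-1-one | CC(=O)[C@@]1(O)CC[C@](C)(Br)[C@@H](Cl)C1 | intermediate
12 | trimethyl{[(1R,3S,4S)-4-bromo-3-chloro-4-methyl-1-{1-[(trimethylsilyl)oxy]ethenyl}cyclohexyl]oxy}silane | C=C(O[Si](C)(C)C)[C@@]1(O[Si](C)(C)C)CC[C@](C)(Br)[C@@H](Cl)C1 | intermediate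
13 | 3-methylbut-2-enal | CC(C)=CC=O | starting material
14 | (3S)-1-[(1R,3S,4S)-4-bromo-3-chloro-4-methyl-1-(trimethylsilyloxy)cyclohexyl]-3-hydroxy-5-methylhex-4-en-1-one | CC(C)=C[C@@H](O)CC(=O)[C@@]1(O[Si](C)(C)C)CC[C@](C)(Br)[C@@H](Cl)C1 | intermediate
15 | (3S)-1-[(1R,3S,4S)-4-bromo-3-chloro-4-methyl-1-(trimethylsilyloxy)cyclohexyl]-5-methyl-3-(triethylsilyloxy)hex-4-en-1-one | CC(C)=C[C@@H](O[Si](CC)(CC)CC)CC(=O)[C@@]1(O[Si](C)(C)C)CC[C@](C)(Br)[C@@H](Cl)C1 | intermediate
16 | {[(1R,3S,4S)-4-bromo-3-chloro-4-methyl-1-[(4S)-6-methyl-4-(triethylsilyloxy)hepta-1,5-dien-2-yl]cyclohexyl]oxy}trimethylsilane | C=C(C[C@H](O[Si](CC)(CC)CC)C=C(C)C)[C@@]1(O[Si](C)(C)C)CC[C@](C)(Br)[C@@H](Cl)C1 | intermediate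
17 | (1R,3S,4S)-4-bromo-3-chloro-1-[(4S)-4-hydroxy-6-methylhepta-1,5-dien-2-yl]-4-methylcyclohexan-1-ol | C=C(C[C@H](O)C=C(C)C)[C@@]1(O)CC[C@](C)(Br)[C@@H](Cl)C1 | target

**Count**
Total steps: 11. Longest linear sequence: 11 steps (from 1 and 2 to 17).

**Steps most likely to fail, with fallbacks**

First, step 6. What may go wrong: proton loss from the C4 cation (elimination to allylic chlorides), capture of bromide on the chlorine face or at C5 after chlorine migration, or incomplete cleavage with boron-induced enolisation of the ketone. The fallback puts the halogens in by classical epoxide chemistry instead of by ether cleavage; it sets out from 7 and comes back at 11.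
- Hydroxyl-directed epoxidation of 7 (VO(acac)2, t-BuOOH, CH2Cl2) should give the cis-epoxy alcohol methyl (1R,3R,6S)-3-hydroxy-6-methyl-7-oxabicyclo[4.1.0]heptane-3-carboxylate F1, with the epoxide oxygen on the face of the C1 hydroxyl.
- Opening with chloride at the secondary carbon with inversion (LiCl, AcOH, THF) places chlorine on C5 trans to both oxygens and gives the chlorohydrin methyl (1R,3S,4S)-3-chloro-1,4-dihydroxy-4-methylcyclohexane-1-carboxylate F2.
- Bromotrimethylsilane (CH2Cl2, 0 °C) converts the tertiary C4 alcohol into the bromide. Retention through the anti chloronium is the classical course for a trans-β-halo alcohol, so the product should be methyl (1R,3S,4S)-4-bromo-3-chloro-1-hydroxy-4-methylcyclohexane-1-carboxylate F3.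
- The one-pot sequence of step 5, kept at −20 °C with one extra equivalent of base for the hydroxyl, takes F3 through the amide (1R,3S,4S)-4-bromo-3-chloro-1-hydroxy-N-methoxy-N,4-dimethylcyclohexane-1-carboxamide F4 to 11.
- This fallback still relies on the chloronium for retention at C4, and it exposes the bromochloride to Grignard reagents once.

Second, step 10. What may go wrong: enolisation instead of methylenation at the hindered ketone, or damage to the tertiary bromide or the silyl ethers by the aluminium Lewis acid. The fallback adds the carbon as a nucleophile and forms the alkene by elimination; it sets out from 15 and comes back at 17.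
- Me3SiCH2MgCl/CeCl3 (THF, −78 → 0 °C), a weakly basic reagent that adds to hindered enolisable ketones, should give the β-hydroxysilane (4S)-2-[(1R,3S,4S)-4-bromo-3-chloro-4-methyl-1-(trimethylsilyloxy)cyclohexyl]-6-methyl-4-(triethylsilyloxy)-1-(trimethylsilyl)hept-5-en-2-ol F5 (either epimer at C2).
- HF·pyridine in THF then effects the Peterson elimination to the 1,1-disubstituted alkene and removes both silyl ethers in the same operation, giving 17 directly.

Third, step 8. What may go wrong: poor facial selectivity on the aldehyde, or slow addition of the hindered enol silane. The fallback moves control from a catalyst acting through an open transition state to a stoichiometric chiral boron enolate reacting through a closed one; it sets out from 11 and comes back at 14.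
- Silylation of the tertiary alcohol only (TMSOTf 1.1 equiv, 2,6-lutidine, CH2Cl2, −78 °C) gives 1-[(1R,3S,4S)-4-bromo-3-chloro-4-methyl-1-(trimethylsilyloxy)cyclohexyl]ethan-1-one F6.
- Enolisation with the appropriate enantiomer of Ipc2BCl and Et3N (Et2O, 0 °C) gives the enol diisopinocampheylborinate F7, which adds to 13 at −78 °C; oxidative work-up (H2O2, pH 7 buffer, MeOH) gives 14.
- The minor carbinol epimer is a diastereomer and should be removable by chromatography.
- The Ipc2BCl antipode that sends methyl-ketone enolates to the aldehyde Si face is the one used.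

**Further compounds**
F1 | step 6 | methyl (1R,3R,6S)-3-hydroxy-6-methyl-7-oxabicyclo[4.1.0]heptane-3-carboxylate | COC(=O)[C@@]1(O)CC[C@]2(C)O[C@@H]2C1
F2 | step 6 | methyl (1R,3S,4S)-3-chloro-1,4-dihydroxy-4-methylcyclohexane-1-carboxylate | COC(=O)[C@@]1(O)CC[C@](C)(O)[C@@H](Cl)C1
F3 | step 6 | methyl (1R,3S,4S)-4-bromo-3-chloro-1-hydroxy-4-methylcyclohexane-1-carboxylate | COC(=O)[C@@]1(O)CC[C@](C)(Br)[C@@H](Cl)C1
F4 | step 6 | (1R,3S,4S)-4-bromo-3-chloro-1-hydroxy-N-methoxy-N,4-dimethylcyclohexane-1-carboxamide | CON(C)C(=O)[C@@]1(O)CC[C@](C)(Br)[C@@H](Cl)C1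
F5 | step 10 | (4S)-2-[(1R,3S,4S)-4-bromo-3-chloro-4-methyl-1-(trimethylsilyloxy)cyclohexyl]-6-methyl-4-(triethylsilyloxy)-1-(trimethylsilyl)hept-5-en-2-ol | CC(C)=C[C@@H](O[Si](CC)(CC)CC)CC(O)(C[Si](C)(C)C)[C@@]1(O[Si](C)(C)C)CC[C@](C)(Br)[C@@H](Cl)C1
F6 | step 8 | 1-[(1R,3S,4S)-4-bromo-3-chloro-4-methyl-1-(trimethylsilyloxy)cyclohexyl]ethan-1-one | CC(=O)[C@@]1(O[Si](C)(C)C)CC[C@](C)(Br)[C@@H](Cl)C1
F7 | step 8 | enol diisopinocampheylborinate of F6 (Ipc stereochemistry not shown) | C=C(OB(C1CC2CC(C1C)C2(C)C)C1CC2CC(C1C)C2(C)C)[C@@]1(O[Si](C)(C)C)CC[C@](C)(Br)[C@@H](Cl)C1
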